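The route rests on cutting ring A at C4–C5 and ring B at C9–C10 (labdane numbering), reading the C3–O/C4/C19–O array as a β-keto ester (C4 = α-carbon) and the C8=C17 methylene as the trace of an oxidatively terminated radical. One operation, a Mn(OAc)3/Cu(OAc)2 oxidative radical bicyclisation, turns an acyclic (E,E)-farnesyl-type 2-methyl-3-oxo ester into the trans-decalin: the C4 radical bonds to C5, the C10 radical to C9, and copper-mediated elimination leaves the exocyclic alkene, setting C4, C5, C9 and C10 under control of a (+)-8-phenylmenthyl ester. The precursor is a linear keto ester made from geranyl acetate; hydride reduction, Takai iodo-olefination and Stille coupling to a stannylbutenolide complete the target.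

Key step: step 5

Numbering used throughout: ring A = C1–C5, C10; ring B = C5–C10; C11 on C9; C17 = methylene carbon on C8; C18 (methyl) and C19 (oxygenated carbon) on C4; C20 = methyl on C10.

Remark: the facial sense of the auxiliary in step 5 is assigned from the shielding model given there, not from a measured result; on that model the (1S,2R,5S) alcohol leads to the target series, and the enantiomeric alcohol would be taken if the sense proved opposite.

Step 1
Reactants: 1 geranyl acetate
Product: 2 (2E,6E)-8-hydroxy-3,7-dimethylocta-2,6-dien-1-yl acetate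
Conditions: SeO2 (0.3 equiv), t-BuOOH (70% aq.), salicylic acid (cat.), CH2Cl2, rt
Reagents that add atoms: selenium dioxide O=[Se]=O (catalytic oxygen carrier); tert-butyl hydroperoxide CC(C)(C)OO (terminal oxidant)
Why: Selenium dioxide allylic oxidation (Riley type, ene reaction then [2,3]-sigmatropic shift) hydroxylates the E-methyl group of the electron-rich terminal alkene, the C2 alkene being deactivated by the allylic acetate, so the new carbinol should be E-configured.

Step 2
Reactants: 2 (2E,6E)-8-hydroxy-3,7-dimethylocta-2,6-dien-1-yl acetate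
Product: 3 (2E,6E)-8-bromo-3,7-dimethylocta-2,6-dien-1-yl acetate
Conditions: CBr4, PPh3, CH2Cl2, 0 °C
Reagents that add atoms: carbon tetrabromide BrC(Br)(Br)Br
Why: Appel reaction; bromide should displace the phosphorus-activated oxygen by SN2 at the primary allylic carbon at 0 °C without allylic transposition or loss of E geometry.

Step 3
Reactants: 4 (+)-8-phenylmenthol; 5 ethyl 2-methyl-3-oxobutanoate
Product: 6 (1S,2R,5S)-8-phenylmenthyl 2-methyl-3-oxobutanoate
Conditions: DMAP (0.3 equiv), toluene, reflux, 4 Å molecular sieves (ethanol removed)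
Reagents that add atoms: none
Why: DMAP-catalysed transesterification of a β-keto ester, driven by removal of ethanol, should load the hindered auxiliary alcohol; the α-stereocentre stays an epimeric mixture, which is irrelevant because it later becomes a planar radical.

Step 4
Reactants: 6 (1S,2R,5S)-8-phenylmenthyl 2-methyl-3-oxobutanoate; 3 (2E,6E)-8-bromo-3,7-dimethylocta-2,6-dien-1-yl acetate
Product: 8 8-phenylmenthyl (6E,10E)-12-acetoxy-2,6,10-trimethyl-3-oxododeca-6,10-dienoate, via sodium lithium dianion 7 (not isolated)
Conditions: NaH, THF, 0 °C; n-BuLi, 0 °C; then 3, 0 °C; aq. NH4Cl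
Reagents that add atoms: none
Why: β-Keto ester dianion γ-alkylation; the terminal carbanion of 7 is the more nucleophilic site and should displace the primary allylic bromide by SN2 much faster than it attacks the acetate, leaving both E alkenes untouched.

Step 5
Reactants: 8 8-phenylmenthyl (6E,10E)-12-acetoxy-2,6,10-trimethyl-3-oxododeca-6,10-dienoate
Product: 12 bicyclic 3-oxo 19-ester 8(17)-ene 11-acetate, via acyclic C4 radical 9 (not isolated), via monocyclic C10 radical 10 (not isolated), via bicyclic C8 radical 11 (not isolated)
Conditions: Mn(OAc)3·2H2O (2.2 equiv), Cu(OAc)2·H2O (1.0 equiv), degassed AcOH (high dilution), rt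
Reagents that add atoms: none
Why: Mn(OAc)3 (trivalent manganese) oxidises the enol form of the β-keto ester by inner-sphere electron transfer to the electrophilic C4 radical 9, which adds 6-endo-trig to C5 of the C5=C10 alkene (C4–C5 bond, ring A) to give tertiary radical 10; 10 adds 6-endo-trig to C9 of the C8=C9 alkene (C10–C9 bond, ring B) to give tertiary radical 11, which Cu(OAc)2 (divalent copper) intercepts and converts by syn β-hydride loss towards the unhindered C17 methyl into the exocyclic alkene. The closest known reaction type is the Mn(OAc)3/Cu(OAc)2 oxidative free-radical polyene cyclisation of 2-substituted β-keto esters, including its version with 8-phenylmenthyl esters. Both rings close through chair-like transition states on the two E alkenes, so H-5 and CH3-10 should end up trans and the C9 acetoxymethyl group equatorial. At C4 the radical is expected to react in the conformer with the ketone oxygen turned away from the ester, which places the ester axial (C19, syn to CH3-10) and the methyl equatorial. The phenyl ring of the auxiliary is taken to stack over one face of the ester-conjugated planar radical (ester carbonyl syn to the ketone carbon), so C5 bonds to the open face; this fixes the absolute configuration of C4 and, through the chair cascade, of C5, C10 and C9, and the minor auxiliary diastereomer is removed by chromatography. The step needs 6-endo over 5-exo closure, secured by trisubstituted alkenes that offer their less substituted carbon and give tertiary radicals, and exocyclic over endocyclic elimination, secured by the preference of the copper intermediate for the least hindered β-hydrogen.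

Step 6
Reactants: 12 bicyclic 3-oxo 19-ester 8(17)-ene 11-acetate
Product: 13 3,11,19-triol
Conditions: LiAlH4, THF, 0 °C then reflux
Reagents that add atoms: none
Why: Hydride reduction; LiAlH4 should attack the C3 ketone along the axial trajectory on the face opposite the axial C19 ester and CH3-10, giving the equatorial alcohol, and on heating cleave the hindered C19 ester (releasing the auxiliary alcohol) and the C11 acetate to the primary alcohols.

Step 7
Reactants: 13 3,11,19-triol
Product: 14 3,19-O-isopropylidene 11-alcohol
Conditions: 2,2-dimethoxypropane, PPTS (cat.), CH2Cl2, rt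
Reagents that add atoms: 2,2-dimethoxypropane COC(C)(C)OC
Why: Acid-catalysed transketalisation should engage only the 1,3-related C3 and C19 hydroxyls in a six-membered isopropylidene acetal, leaving the isolated primary C11 hydroxyl free (a mixed ketal there is lost on aqueous work-up).

Step 8
Reactants: 14 3,19-O-isopropylidene 11-alcohol
Product: 15 3,19-O-isopropylidene 11-aldehyde
Conditions: Dess–Martin periodinane, NaHCO3, CH2Cl2, 0 °C
Reagents that add atoms: none
Why: Dess–Martin oxidation under buffered, non-basic conditions should give the β,γ-unsaturated aldehyde without epimerisation at C9 or migration of the exocyclic alkene; the crude aldehyde is used at once.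

Step 9
Reactants: 15 3,19-O-isopropylidene 11-aldehyde
Product: 16 (E)-12-iodo-11-ene acetonide
Conditions: CrCl2 (excess), CHI3, THF/1,4-dioxane, 0 °C to rt
Reagents that add atoms: iodoform IC(I)I
Why: Takai olefination; the geminal dichromium species from CHI3 and CrCl2 (divalent chromium) adds to the aldehyde and elimination should give the E-iodoalkene, the bulky C9 substituent reinforcing E selectivity.

Step 10
Reactants: 17 3-bromofuran-2(5H)-one
Product: 18 3-(tributylstannyl)furan-2(5H)-one
Conditions: (Bu3Sn)2, Pd(PPh3)4 (5 mol %), toluene, 100 °C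
Reagents that add atoms: hexabutylditin CCCC[Sn](CCCC)(CCCC)[Sn](CCCC)(CCCC)CCCC
Why: Palladium-catalysed stannylation of an alkenyl bromide with a distannane (oxidative addition to zerovalent palladium, Sn–Sn transmetalation, reductive elimination) should give the α-stannyl butenolide.

Step 11
Reactants: 16 (E)-12-iodo-11-ene acetonide; 18 3-(tributylstannyl)furan-2(5H)-one
Product: 19 3,19-O-isopropylidene-14-deoxy-11,12-didehydroandrographolide
Conditions: Pd2(dba)3 (5 mol %), AsPh3 (20 mol %), CuI (20 mol %), NMP, rt
Reagents that add atoms: none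
Why: Stille coupling with CuI co-catalysis runs under neutral conditions with retention of the alkene geometry of 16 and should join C12 to C13 without disturbing the base-sensitive butenolide.

Step 12
Reactants: 19 3,19-O-isopropylidene-14-deoxy-11,12-didehydroandrographolide
Product: 20 14-deoxy-11,12-didehydroandrographolide
Conditions: AcOH/H2O (3:1), rt
Reagents that add atoms: none
Why: Mild aqueous acid hydrolysis of the isopropylidene acetal should free the 3,19-diol, the exocyclic alkene and the dienyl butenolide being inert to AcOH at room temperature.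

Step 13
Reactants: 20 14-deoxy-11,12-didehydroandrographolide
Product: 21 19-O-acetyl-14-deoxy-11,12-didehydroandrographolide (target)
Conditions: Ac2O (1.1 equiv), pyridine, CH2Cl2, −20 to 0 °C
Reagents that add atoms: acetic anhydride CC(=O)OC(C)=O
Why: Selective acylation; with a limiting amount of Ac2O at low temperature the primary C19 hydroxyl should react faster than the secondary C3 hydroxyl, which is flanked by the quaternary C4.

Compound list

1 | geranyl acetate, (2E)-3,7-dimethylocta-2,6-dien-1-yl acetate | CC(C)=CCC/C(C)=C/COC(C)=O | starting material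
2 | (2E,6E)-8-hydroxy-3,7-dimethylocta-2,6-dien-1-yl acetate | OC/C(C)=C/CC/C(C)=C/COC(C)=O | intermediate
3 | (2E,6E)-8-bromo-3,7-dimethylocta-2,6-dien-1-yl acetate | BrC/C(C)=C/CC/C(C)=C/COC(C)=O | intermediate
4 | (+)-8-phenylmenthol, (1S,2R,5S)-5-methyl-2-(2-phenylpropan-2-yl)cyclohexan-1-ol | CC(C)(c1ccccc1)[C@H]1CC[C@H](C)C[C@@H]1O | starting material
5 | ethyl 2-methyl-3-oxobutanoate | CCOC(=O)C(C)C(C)=O | starting material
6 | (1S,2R,5S)-5-methyl-2-(2-phenylpropan-2-yl)cyclohexyl 2-methyl-3-oxobutanoate (both C2 epimers) | CC(=O)C(C)C(=O)O[C@H]1C[C@@H](C)CC[C@@H]1C(C)(C)c1ccccc1 | intermediate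
7 | sodium lithium dianion of 6 (C2 and C4 of the butanoate deprotonated) | [Li+].[Na+].[CH2-]C(=O)[C-](C)C(=O)O[C@H]1C[C@@H](C)CC[C@@H]1C(C)(C)c1ccccc1 | intermediate (not isolated)
8 | (1S,2R,5S)-8-phenylmenthyl (6E,10E)-12-acetoxy-2,6,10-trimethyl-3-oxododeca-6,10-dienoate (both C2 epimers) | CC(=O)OC/C=C(C)/CC/C=C(C)/CCC(=O)C(C)C(=O)O[C@H]1C[C@@H](C)CC[C@@H]1C(C)(C)c1ccccc1 | intermediate
9 | acyclic C4 radical of 8 (radical at C2 of the dodecadienoate) | CC(=O)OC/C=C(C)/CC/C=C(C)/CCC(=O)[C](C)C(=O)O[C@H]1C[C@@H](C)CC[C@@H]1C(C)(C)c1ccccc1 | intermediate (not isolated)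
10 | monocyclic C10 radical: ring A closed by the C4–C5 bond, C3 ketone, C4 with CH3 and axial ester, (E)-6-acetoxy-4-methylhex-4-enyl chain on C5, radical centre C10 carrying CH3 | CC(=O)OC/C=C(C)/CC[C@@H]1[C@](C)(C(=O)O[C@H]2C[C@@H](C)CC[C@@H]2C(C)(C)c2ccccc2)C(=O)CC[C]1C | intermediate (not isolated)
11 | bicyclic C8 radical: trans-decalin as in 12, radical centre C8 carrying CH3 | C[C]1CC[C@@H]2[C@](C)(C(=O)O[C@H]3C[C@@H](C)CC[C@@H]3C(C)(C)c3ccccc3)C(=O)CC[C@@]2(C)[C@@H]1COC(C)=O | intermediate (not isolated)
12 | bicyclic keto ester: trans-decalin (H-5 trans to CH3-10), C3 ketone, C4 with equatorial CH3 (C18) and axial (1S,2R,5S)-8-phenylmenthyl ester carbon (C19) syn to CH3-10, C8=C17 methylene, equatorial CH2OAc (C11) on C9 on the face of CH3-10; ring configuration as in 21 | C=C1CC[C@@H]2[C@](C)(C(=O)O[C@H]3C[C@@H](C)CC[C@@H]3C(C)(C)c3ccccc3)C(=O)CC[C@@]2(C)[C@@H]1COC(C)=O | intermediate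
13 | 3,11,19-triol: as 12 with equatorial 3-OH (same face as C19 and CH3-10), CH2OH at C4 (C19) and CH2OH at C9 (C11) | C=C1CC[C@@H]2[C@](C)(CO)[C@H](O)CC[C@@]2(C)[C@@H]1CO | intermediate
14 | 3,19-O-isopropylidene acetal of 13 (1,3-dioxane fused to ring A), free 11-OH | C=C1CC[C@@H]2[C@]3(C)COC(C)(C)O[C@@H]3CC[C@@]2(C)[C@@H]1CO | intermediate
15 | C11 aldehyde of 14 (CHO equatorial on C9) | C=C1CC[C@@H]2[C@]3(C)COC(C)(C)O[C@@H]3CC[C@@]2(C)[C@@H]1C=O | intermediate
16 | (E)-2-iodoethenyl compound: C9–CH=CH–I, acetonide retained | C=C1CC[C@@H]2[C@]3(C)COC(C)(C)O[C@@H]3CC[C@@]2(C)[C@@H]1/C=C/I | intermediate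
17 | 3-bromofuran-2(5H)-one | O=C1OCC=C1Br | starting material
18 | 3-(tributylstannyl)furan-2(5H)-one | CCCC[Sn](CCCC)(CCCC)C1=CCOC1=O | intermediate
19 | 3,19-O-isopropylidene-14-deoxy-11,12-didehydroandrographolide (11E) | C=C1CC[C@@H]2[C@]3(C)COC(C)(C)O[C@@H]3CC[C@@]2(C)[C@@H]1/C=C/C1=CCOC1=O | intermediate
20 | 14-deoxy-11,12-didehydroandrographolide (11E; 3,19-diol) | C=C1CC[C@@H]2[C@](C)(CO)[C@H](O)CC[C@@]2(C)[C@@H]1/C=C/C1=CCOC1=O | intermediate
21 | 19-O-acetyl-14-deoxy-11,12-didehydroandrographolide (3R,4R,5S,9R,10R in labdane numbering; 11E) | C=C1CC[C@@H]2[C@](C)(COC(C)=O)[C@H](O)CC[C@@]2(C)[C@@H]1/C=C/C1=CCOC1=O | target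

Total step count: 13. Longest linear sequence: 11 steps (steps 1, 2, 4, 5, 6, 7, 8, 9, 11, 12, 13); steps 3 and 10 are side branches.

Steps most likely to fail

Step 5. The facial discrimination by the auxiliary ester may be weak, and β-hydride loss from the copper intermediate may partly give endocyclic alkenes, so that the desired diastereomer is hard to obtain pure. The fallback gives up auxiliary control for a racemic cyclisation followed by resolution through covalent diastereomers. It sets out from 3 and 5: the dianion of 5 (NaH, n-BuLi, THF, 0 °C) is alkylated with 3 to give ethyl (6E,10E)-12-acetoxy-2,6,10-trimethyl-3-oxododeca-6,10-dienoate F1. Mn(OAc)3·2H2O/Cu(OAc)2·H2O in AcOH should then give the racemic bicyclic ethyl keto ester F2 (relative configuration as in 12), LiAlH4 the racemic triol F3, and 2,2-dimethoxypropane/PPTS the racemic acetonide alcohol F4. Esterification of F4 with (S)-O-acetylmandelic acid (DCC, cat. DMAP, CH2Cl2, 0 °C) gives two diastereomeric esters that are separated by chromatography. Methanolysis (K2CO3, MeOH) of the diastereomer with the target ring configuration, the (S)-O-acetylmandelate F5, comes back to the route at 14.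

Step 9. Addition of the chromium reagent to the hindered, α-branched aldehyde may be slow, allowing epimerisation at C9, migration of the exocyclic alkene into conjugation and erosion of E selectivity. The fallback replaces the one-step iodo-olefination by an alkyne route. It sets out from 15: Ohira–Bestmann homologation (dimethyl (1-diazo-2-oxopropyl)phosphonate, K2CO3, MeOH, 0 °C) should give the terminal alkyne F6. Syn hydrozirconation with Cp2Zr(H)Cl (THF, rt), which prefers the terminal alkyne over the 1,1-disubstituted alkene, followed by I2 should give the E-iodoalkene with retention and comes back to the route at 16.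

Step 13. Discrimination between the neopentyl primary and the hindered secondary hydroxyl may be poor, leading to over-acylation or acyl migration. The fallback activates the primary oxygen through a tin acetal and does not rely on the innate rate difference. It sets out from 20: Bu2SnO (toluene/MeOH, reflux, water removed) should give the 3,19-O-dibutylstannylene acetal F7, whose primary oxygen is acylated by AcCl (1.0 equiv, CH2Cl2, 0 °C); aqueous work-up comes back to the route at 21.

Further compounds

F1 | step 5 | ethyl (6E,10E)-12-acetoxy-2,6,10-trimethyl-3-oxododeca-6,10-dienoate | CCOC(=O)C(C)C(=O)CC/C(C)=C/CC/C(C)=C/COC(C)=O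
F2 | step 5 | racemic bicyclic ethyl keto ester (relative configuration as in 12; both enantiomers written) | C=C1CC[C@@H]2[C@](C)(C(=O)OCC)C(=O)CC[C@@]2(C)[C@@H]1COC(C)=O.C=C1CC[C@H]2[C@@](C)(C(=O)OCC)C(=O)CC[C@]2(C)[C@H]1COC(C)=O
F3 | step 5 | racemic 3,11,19-triol (relative configuration as in 13; both enantiomers written) | C=C1CC[C@@H]2[C@](C)(CO)[C@H](O)CC[C@@]2(C)[C@@H]1CO.C=C1CC[C@H]2[C@@](C)(CO)[C@@H](O)CC[C@]2(C)[C@H]1CO
F4 | step 5 | racemic 3,19-O-isopropylidene 11-alcohol (relative configuration as in 14; both enantiomers written) | C=C1CC[C@@H]2[C@]3(C)COC(C)(C)O[C@@H]3CC[C@@]2(C)[C@@H]1CO.C=C1CC[C@H]2[C@@]3(C)COC(C)(C)O[C@H]3CC[C@]2(C)[C@H]1CO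
F5 | step 5 | (S)-O-acetylmandelate of 14 at O11 (diastereomer with the target ring configuration) | C=C1CC[C@@H]2[C@]3(C)COC(C)(C)O[C@@H]3CC[C@@]2(C)[C@@H]1COC(=O)[C@@H](OC(C)=O)c1ccccc1
F6 | step 9 | terminal alkyne: C9–C≡CH, acetonide retained | C=C1CC[C@@H]2[C@]3(C)COC(C)(C)O[C@@H]3CC[C@@]2(C)[C@@H]1C#C
F7 | step 13 | 3,19-O-dibutylstannylene acetal of 20 | C=C1CC[C@@H]2[C@]3(C)CO[Sn](CCCC)(CCCC)O[C@@H]3CC[C@@]2(C)[C@@H]1/C=C/C1=CCOC1=O
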